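The rate constants are invented; the flask was simulated.

Slowness is the hazard in this flask: double product leaks to its isomer with a half-life, by the forward step alone, of 30.1 min, shorter than the run, so a scarce charge must go into the right recipe.

    substrate + coupling partner → single product + released group (k1 = 0.90 M⁻¹ min⁻¹)
    substrate + released group → side product (k2 = 0.062 M⁻¹ min⁻¹)
    coupling partner + single product → double product + released group (k3 = 0.84 M⁻¹ min⁻¹)
    double product ⇌ isomer of the product (K4 = 1.3, k4 = 0.023 min⁻¹)

| flask | substrate | coupling partner | time | remark |
|---|---|---|---|---|
| south | 0.050 M | 0.0900 M | 40 min | everything together in a closed stirred flask, run for 40 min |
| north-west | 0.050 M (fed, over 40.0 min) | 0.0900 M | 40 min | a stirred flask in which substrate is dosed at a steady rate over 40.0 min without added volume, worked up at 40 min |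
| south-west | 0.050 M | 0.0900 M (fed, over 40.0 min) | 40 min | all but coupling partner at the start; coupling partner goes in evenly over 40.0 min, the run ends at 40 min |
| east | 0.050 M | 0.0900 M |  | one stirred flow tank at steady state, fed with the mixture as stated, mean residence time 40 min |

- the set-up with the highest amount of double product at the outlet or at the end, in percent of the substrate put in ("none" if the first two lie within 2 percentage points) (south / north-west / south-west / east / none)
- amount of double product at the outlet or at the end, in percent of the substrate put in, south
- amount of double product at the outlet or at the end, in percent of the substrate put in, north-west
- amount of double product at the outlet or at the end, in percent of the substrate put in, south-west
- amount of double product at the outlet or at the end, in percent of the substrate put in, east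

- the stated concentrations are those of everything mixed, before any reaction; amounts are the same in each set-up
- the feed brings no volume worth counting
- run time (south): 40 min

The choice of recipe for the next run can be reckoned as two factors: the pool, meaning double product plus isomer, and the part of it that stays double product. A newly made pool is pure double product, while a very old one tends to 43.5% double product. Between these ends the share relaxes at the forward plus the back constant, 0.0407 min⁻¹. Taking the mean age of the pool as half the run in a flask charged together gives 68.5% for the kept share, the fraction of the pool still double product at the end.

The couplings have similar constants, and the side step has a far smaller constant than the first coupling, so it is dropped from this estimate. The pool then follows exposure, meaning constant times partner level times time: pool equals one minus (one plus exposure) times exp(−exposure). Coupling partner is the limiting reagent for double product, at 1.80 equivalents against the two required. Its level falls, so half its charge serves as the mean. South thus has exposure 1.57, pool 46.4% and 31.8% double product.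

Each dosed flask is roughly taken at a third of full contact, meaning the whole partner charge for the whole run, which makes exposure 1.04, with a pool aged a quarter of the run, so its kept share is 81.1%. That one rough figure serves both: 22.7% for north-west and 22.7% for south-west. The tank, taken at south's exposure, has a pool equal to the square of exposure over one plus exposure, and the pool at its outlet has ages spread exponentially about the residence time, so its kept share is 65.0% and its estimate 24.2%. The recipe to charge is south, ahead of the others.

The forecast, noting that “both couplings have similar rate constants”, gives 33%, 23.4%, 20.6% and 22.6% for south, north-west, south-west and east, picks south, and places south-west and the tank lower than this reckoning does.

The flasks give 33.3% in south, 23.3% in north-west, 20.3% in south-west and 22.5% in east, and south leads. In south, single product had a half-life of 13 min toward double product at 7.45 min, shorter than the 30 min of double product toward its isomer by the forward rate at 40.0 min. South's kept share reads 68.8% against the reckoned 68.5%. For the neighbour of south charged with 0.054 M of coupling partner, half-charge exposure is 0.940, and with the same kept share it gives 16.6%, while that flask holds 16.4% double product.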